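It is easy to rank these flasks by how little Q is lost to L and to forget that D does not stay D: D ⇌ G keeps moving it on, so when D was made counts as well. So ask first where [D]/([D] + [G]) comes to rest, then how fast it gets there.

| flask | Q | J | remark | time |
|---|---|---|---|---|
| Saturday's | 20 mM | 21 mM | run made earlier |  |
| Thursday's | 20 mM | 10 mM | run made earlier |  |
| Wednesday's | 20 mM | 16 mM | run made earlier |  |
| Friday's | 30 mM | 21 mM | run made earlier |  |
| teal | 20 mM (fed, over 4.0 d) | 21.0 mM | all else is in the flask from the start; the feed brings no volume worth counting | 6.0 d |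
| grey | 20 mM | 21.0 mM | everything together at the start | 6.0 d |
| red | 20 mM (in portions, 3, over 4.0 d) | 21.0 mM | first portion at the start, last at 4.0 d | 6.0 d |
| amber | 20 mM | 21.0 mM (fed, over 4.0 d) | all else is in the flask from the start; the feed brings no volume worth counting | 6.0 d |

- Saturday's (time / d: D / %, Q / %): 0.250: 67.2, 17.1; 0.417: 66.0, 10.5; 0.625: 62.3, 6.4; 1.04: 55.7, 2.4; 1.67: 46.9, 1.9; 2.50: 39.2, 0.4; 4.00: 31.3, 0
- Thursday's (time / d: D / %, Q / %): 0.250: 32.5, 55.6; 0.833: 24.2, 38.5; 1.25: 18.5, 35.4; 2.08: 12.3, 28.6; 3.00: 9.3, 25.7; 4.00: 7.3, 23.5; 5.00: 6.5, 22.1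
- Wednesday's (time / d: D / %, Q / %): 0.625: 48.4, 19.2; 1.25: 38.8, 10.6; 2.08: 31.0, 6.9; 3.00: 24.2, 4.3; 4.00: 21.3, 2.5; 5.00: 18.5, 2.6
- Friday's (time / d: D / %, Q / %): 1.04: 33.0, 13.4; 2.08: 22.1, 8.4; 3.00: 16.7, 6.0; 4.00: 15.1, 4.2; 5.00: 13.3, 3.6

(readings scatter by 0.5 percentage points)

- percentages count the Q that a species holds: one L counts as two
- steps thought possible: Q + J -> D; D <-> G; Q + D -> L

* which flask leads in amount of D, in percent of the Q charged ("all alike" within 1.5 percentage points) (teal / grey / red / amber / all alike)
* how much D is there at the end, in percent of the Q charged: teal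
* how much D is there at the end, in percent of the Q charged: grey
* how much D is there at the end, in percent of the Q charged: red
* how much D is there at the end, in percent of the Q charged: amber

Each J consumed leaves one D, one G or one whole L, which holds two Q and so counts as two in the percentages, and the Q balance holds too. So once J has reacted, D + G equals twice J's share of the Q charged, minus the whole charge, plus the Q left. Suppose that holds for Wednesday's 16 mM of J at 5.00 d, when Q reads 2.6%. The reading then gives 0.296, the rest share φ: the equilibrium fraction of D in D + G. Thursday's last reading gives 0.294 the same way.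

How fast? Both directions are first-order, so the gap to rest shrinks exponentially at one rate λ, the sum of forward and back constants. On Saturday's run, with Q down to 2.4% at 1.04 d, D falls 17 percentage points and then 7.9 points over nearly equal intervals. That reads as λ = 0.491 d⁻¹, a half-time of 1.41 d.

A portion of D aged a at the end therefore keeps φ plus the remainder times exp(−λa). I average that over the ages in each flask, taking D as made when the dosed species arrives:

| Flask | D made | Reckoned end share |
|---|---|---|
| grey | at the start | 0.333 |
| red | in portions | 0.429 |
| teal, amber | steadily | 0.411 |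

Red's last portion is younger on average than teal's feed. Taking D + G as equal in those two and near the charge, the gap is about 1.8 points, against a margin of 1.5 points. So I commit, narrowly, to red.

The forecast differs, putting teal first with teal 38%, grey 27%, red 35% and amber 19%, on the ground that “Late-fed D has not yet relaxed”.

    Q + J → D, rate k1*[Q]*[J]^1.5 (k = 0.0806 M⁻¹·⁵ s⁻¹)
    D ⇌ G (K = 2.21, k = 4.64 × 10⁻⁶ s⁻¹)
    Q + D → L (k = 6.50 × 10⁻⁴ M⁻¹ s⁻¹)

The flasks give teal 33.3%, grey 26.8%, red 34.8% and amber 19.9%, so red leads. Red's end share is 0.411 and teal's 0.395, against my 0.429 and 0.411. In grey the forward step from D to G has a half-life of 1.7 d, shorter than the 6.0 d run, and grey's share stands at 0.334. Amber ends at 0.389 with L at 49.0%. Left until 60.0 d, amber holds 15.9% of D beside 35.1% of G, a share of 0.312 against φ of 0.296.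

The numbers in the tables stem from a simulated flask from invented constants; the scatter is artificial.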